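## Structural features

- The target is an achiral chain of six benzene rings (A to F, counted from the 2,4,6-trihydroxyphenoxy end). The rings are joined only by five diaryl ether oxygens and carry sixteen free phenolic hydroxyls; there is no stereocentre and no ring-to-ring C–C bond.
- Rings A, B, D and F have simple, symmetric patterns: A is 2,4,6-trihydroxyphenyl, B and D are 3,5-dihydroxy-1,4-dioxygenated, and F is 3,4,5-trihydroxyphenyl.
- Rings C and E each have five contiguous oxygen-bearing carbons (two neighbouring ether carbons followed by three hydroxyl carbons) and a single CH.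
- Every inter-ring oxygen is flanked by ortho oxygen substituents on at least one of its two rings, so each diaryl ether is sterically congested.
- The free polyphenol is very electron-rich, air-sensitive and polar, so all hydroxyls stay masked as methyl ethers until the last step.
- The real difficulty is regiochemical: placing five oxygens on ring C (and on ring E) with two different aryloxy groups on defined neighbouring carbons.
- The key step exploits ring C. Numbering C-1 as the carbon bound to the ring B oxygen and C-2 as the CH, carbons C-3 to C-6 with their four oxygens map onto the four carbons of a squaric ester, and C-1/C-2 map onto a 1-aryloxyvinyl group.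
- This mapping puts the squarate carbinol oxygen at C-6, ortho to the ring B ether, so it is the hindered oxygen that must carry ring D; the ketene-derived oxygen at C-3, next to the CH, is the one to methylate.

## Logic of the disconnections

**27 to 26.** Fifteen O–CH3 bonds are cut. The polyphenol cannot be carried through any bond-forming step, and methyl ethers are the one mask that survives base, peracid, organolithium and heat. The forward step must cleave all of them without touching the five diaryl ethers.

**26 to 24.** The C-4 hydroxyl of ring E is traced to a formyl group (C–O from C–C). The formyl group is there because it activates ring E for the preceding ether formation. The hydroxyl it leaves needs no methylation, since the next step unmasks everything. The oxidation must pick the aldehyde over six electron-rich rings.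

**24 to 18 plus 23.** The bond from the ring D phenol oxygen to C-1 of ring E is cut. This is the most convergent cut (four rings plus two), and C-1 of ring E is para to the formyl group. The forward step is a substitution between a 2,6-dimethoxyphenoxide and a fluoride that has an aryloxy neighbour.

**23 to 20 plus 21, then 20 to 19 to 2.** The ring F oxygen to ring E carbon bond is cut. This carbon is meta to the formyl group and cannot be reached by addition–elimination, so a copper-catalysed coupling at a C–I bond is used. The iodine comes from electrophilic substitution of 2 at its only open position. The formyl group is masked as the acetal during coupling so that the para fluoride is switched off. Ring E thus comes from 2 in three steps.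

**18 to 16 to 15 plus 2.** Ring D is cut off at the ring C oxygen to ring D carbon bond, and its second oxygen is traced to the formyl group of 2. The forward substitution must generate a phenoxide flanked by a methoxy and a bulky aryloxy group; it is released from its silyl ether by fluoride.

**15 to 14.** One O–CH3 bond on ring C (the C-3 oxygen) is cut. The two oxygens of the ring C hydroquinone must be told apart. In 14 the ketene-derived oxygen is the only free one, so methylation needs no selectivity.

**14 to 11 (key step).** The ring C bond between C-2 (the CH) and C-3 is cut in a retro-6π sense, and the four-membered ring bond between C-3 and C-6 is restored in a retro-4π sense. Ring C reduces to a squarate adduct with all five oxygens already in place. The forward step needs outward rotation of the C-4 oxygen substituent and a clean unimolecular closure.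

**11 to 7 plus 8.** The C–C bond between the carbinol carbon and the oxygen-bearing vinyl carbon is cut, together with the O–Si bond. The symmetric dione 8 takes one nucleophile without a regiochemical question. Two design changes are made here:
- The tertiary alkoxide is silylated in the same flask. A free hydroquinone would oxidise in air and would need a selective mono-alkylation.
- The nucleophile is made by bromine–lithium exchange on 7, not by deprotonation of a plain aryl vinyl ether. Rings A and B hold four hydrogens flanked by two oxygens each, and these are at least as acidic as the vinyl hydrogen.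

**7 to 5 plus 6.** The vinyl C–O bond is cut. A copper-catalysed coupling of the phenol with the geminal dibromide installs the vinyl group and the exchange handle in one step.

**5 to 3 to 1 plus 2.** The phenol oxygen of ring B is traced to the formyl group of 2, and the A–B ether to a substitution of the para fluoride by 1. The same two-step logic serves rings B and D.

## Other disconnections considered

**Alternative 1: triple decarbonylation of a tris-depside.**
- Cut: the three bonds from the oxygens on rings A, C and E to the ipso carbons of rings B, D and F, each traced back to an aryl ester. The precursor is tris-depside A2.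
- Forward key step: Ni(cod)2 or Pd(OAc)2 with a chelating bis(dialkylphosphino)alkane inserts into each acyl C–O bond, loses CO and closes the C–O bond by reductive elimination, three times, to give the hexadecamethyl ether A1.
- In favour: ester formation between an acid and a hindered phenol is easier than any substitution in the chosen plan, which makes it the better of the two on that point. No formyl activating group or peracid is needed. Final deprotection is equal to the chosen plan.
- Against: this ether synthesis is best established for electron-poor acyl partners and unhindered aryloxy groups. Here every acyl ring is an electron-rich dimethoxy-oxybenzoate and every aryloxy oxygen has two ortho oxygen neighbours. Oxidative addition, CO loss and reductive elimination should all be slow, and the sequence must succeed three times in one molecule.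
- Structure: A2 already contains the B–C and D–E ethers and both pentaoxygenated rings as phenols, so the cut leaves the central problem untouched. The chosen plan solves ring C by construction.
- Step economy: three ethers in one operation would beat three substitution/oxidation pairs, but only after rings C and E have been made some other way.

**Alternative 2: Danheiser benzannulation for ring D.**
- Cut: ring D is divided into a four-carbon unit, the cyclobutenone A4 that carries rings E and F, and a two-carbon unit, the ethynyl ether A5 of the A–B–C triad.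
- Forward key step: heating opens A4 to a vinylketene, which adds across the alkyne of A5 (alkyne CH to ketene carbon). A second 4π opening and a 6π closure give the phenol A3.
- In favour: it is a three-plus-three junction and so better than the chosen plan in convergence. It belongs to the same electrocyclic family, so mechanistic reliability is equal. Regiochemistry follows from the polarisation of the ynol ether. The ethyl ether and free hydroxyl of ring D disappear in the final dealkylation.
- Against: ring D is the ring that least needs construction, because 2 supplies it in two routine steps. A4 and A5 each contain a pentaoxygenated ring whose synthesis is still open. A5 is the alkynyl ether of the most hindered phenol in the molecule. The bimolecular ketene–alkyne step competes with ketene dimerisation.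
- Step economy: worse overall, because the ring-forming step is spent on the easy ring and rings C and E still need their own solutions.

**Alternative 3: biomimetic Claisen folding for ring A.**
- Cut: the ring A bond between the aryloxy-bearing carbon and the former ester carbon. The precursor is the diketo ester A7.
- Forward key step: base forms the polyanion of A7, and the aryloxy-bearing C-6 attacks the ester carbonyl to give the free phloroglucinol ring of A6.
- In favour: ring A arrives unprotected, so three methyl ethers and the oxidation-prone phenol 1 are avoided; on this point it is better than the chosen plan. Conditions are mild.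
- Against: ring A is the cheapest ring to buy. Building it last puts the most advanced pentamer through an alkylation with a triketide chain and then through polyanion chemistry. C-6 is the least acidic carbon of the chain, and lactone formation or aldol closure are the usual outlets.
- Comparison: A6 still needs demethylation of thirteen ethers, so the last step is equal. It is fully linear and places the riskiest C–C bond formation at the end, whereas the chosen plan makes its ring early on small material. It also says nothing about rings C and E.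

Key step: step 5

Remarks on the chemistry:
- Assumption: 1, 2, 6, 8 and 21 are bought.
- Assumption: 10 and 11 are racemic; their single stereocentre is destroyed in step 5, and the target is achiral.
- In names, "AB-aryloxy" stands for 2,6-dimethoxy-4-(2,4,6-trimethoxyphenoxy)phenoxy.
- Hazard choices: no tin reagent, no tert-butyllithium and no diazo compound is used. Compounds 6 and 8, iodomethane and BBr3 need closed handling, and the bromomethane off-gas of step 14 is scrubbed.

## Steps

Step 1
Reactants: 1 2,4,6-trimethoxyphenol; 2 4-fluoro-2,6-dimethoxybenzaldehyde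
Product: 3 2,6-dimethoxy-4-(2,4,6-trimethoxyphenoxy)benzaldehyde
Conditions: K2CO3, DMF, 100 °C, argon
Reagents that add atoms: none
Why: Nucleophilic aromatic substitution by addition–elimination; the fluoride is para to the formyl group, which stabilises the anionic adduct, and argon protects the electron-rich phenoxide from oxidation.

Step 2
Reactants: 3 2,6-dimethoxy-4-(2,4,6-trimethoxyphenoxy)benzaldehyde
Product: 5 2,6-dimethoxy-4-(2,4,6-trimethoxyphenoxy)phenol, via aryl formate 4 (not isolated)
Conditions: mCPBA, CH2Cl2, 0 °C to rt; aq. Na2SO3/NaHCO3 wash; then K2CO3 (cat.), MeOH, rt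
Reagents that add atoms: 3-chloroperoxybenzoic acid (mCPBA), O=C(OO)c1cccc(Cl)c1
Why: Dakin-type Baeyer–Villiger oxidation; the electron-rich 2,6-dimethoxyaryl group migrates in preference to hydrogen, and the labile aryl formate is cleaved by methanolysis.

Step 3
Reactants: 5 2,6-dimethoxy-4-(2,4,6-trimethoxyphenoxy)phenol; 6 1,1-dibromoethene
Product: 7 2-[(1-bromoethenyl)oxy]-1,3-dimethoxy-5-(2,4,6-trimethoxyphenoxy)benzene
Conditions: CuI (10 mol %), 2,2'-bipyridine (20 mol %), K3PO4, toluene, 80 °C, sealed vessel, argon, excess 6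
Reagents that add atoms: none
Why: Copper-catalysed Ullmann-type coupling of a phenol with a 1,1-dibromoalkene, which should stop at the 1-bromoenol ether because the product is more electron-rich and more hindered than 6; the bromine left on the oxygen-bearing carbon fixes the site of the later metalation.

Step 4
Reactants: 7 2-[(1-bromoethenyl)oxy]-1,3-dimethoxy-5-(2,4,6-trimethoxyphenoxy)benzene; 8 dimethyl squarate
Product: 11 4-(tert-butyldimethylsilyloxy)-2,3-dimethoxy-4-[1-(AB-aryloxy)ethenyl]cyclobut-2-en-1-one (racemic), via 1-(AB-aryloxy)vinyllithium 9 (not isolated), via lithium alkoxide 10 (not isolated)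
Conditions: n-BuLi, THF, −78 °C, 10 min; cannulation into 8, THF, −78 °C; TBSOTf, −78 to −40 °C; aq. NaHCO3
Reagents that add atoms: tert-butyldimethylsilyl trifluoromethanesulfonate (TBSOTf), CC(C)(C)[Si](C)(C)OS(=O)(=O)C(F)(F)F
Why: Bromine–lithium exchange is far faster at −78 °C than ortho-lithiation of the methoxyarenes, and 1,2-addition to one carbonyl of the symmetric squaric ester gives a single tertiary alkoxide (new stereocentre racemic, erased in step 5); silylation in the same flask marks the oxygen that must later carry ring D.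

Step 5
Reactants: 11 4-(tert-butyldimethylsilyloxy)-2,3-dimethoxy-4-[1-(AB-aryloxy)ethenyl]cyclobut-2-en-1-one
Product: 14 4-(tert-butyldimethylsilyloxy)-2,3-dimethoxy-5-(AB-aryloxy)phenol, via dienylketene 12 (not isolated), via cyclohexadienone 13 (not isolated)
Conditions: toluene (0.02 M, degassed), 110 °C, argon
Reagents that add atoms: none
Why: This is a Moore rearrangement of a 4-alkenyl-4-silyloxycyclobutenone, the known thermal route from squaric ester adducts to polyoxygenated hydroquinone monoethers. Heating causes conrotatory 4π-electrocyclic opening of the bond between the carbonyl carbon and the silyloxy-bearing carbon and gives the dienylketene 12. The silyloxy group is a donor and rotates outward, which turns the 1-aryloxyvinyl group inward, next to the ketene. Thermal disrotatory 6π-electrocyclisation then joins the ketene carbon to the vinyl CH2 carbon and closes ring C as the six-membered dienone 13, the only ring and the only skeletal bond formed. Tautomerisation of the CH2–C=O unit gives the phenol 14 and makes the cascade irreversible. No stereocentre is created, and the one in 11 is lost. Regiochemistry is not a variable, because the squarate delivers four oxygenated carbons in fixed order and the vinyl unit delivers the carbon bearing the ring B oxygen and the lone CH. The step needs torquoselectivity and unimolecular closure, which the C-4 donor, high dilution and the absence of nucleophiles should secure, and the silyl group leaves free only the ketene-derived hydroxyl, the one to be methylated.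

Step 6
Reactants: 14 4-(tert-butyldimethylsilyloxy)-2,3-dimethoxy-5-(AB-aryloxy)phenol
Product: 15 tert-butyl[6-(AB-aryloxy)-2,3,4-trimethoxyphenoxy]dimethylsilane
Conditions: MeI, K2CO3, acetone, 40 °C
Reagents that add atoms: iodomethane, CI
Why: Williamson O-methylation of the only free phenol; the hindered aryl silyl ether should survive carbonate in acetone, so no selectivity between two hydroxyls is required.

Step 7
Reactants: 15 tert-butyl[6-(AB-aryloxy)-2,3,4-trimethoxyphenoxy]dimethylsilane; 2 4-fluoro-2,6-dimethoxybenzaldehyde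
Product: 16 4-[6-(AB-aryloxy)-2,3,4-trimethoxyphenoxy]-2,6-dimethoxybenzaldehyde
Conditions: CsF (20 mol %), DMSO, 80 °C, argon
Reagents that add atoms: none
Why: Fluoride-triggered desilylative nucleophilic aromatic substitution; fluoride frees the hindered phenoxide, which displaces the para-formyl-activated fluoride of 2, and the fluoride released carries the chain.

Step 8
Reactants: 16 4-[6-(AB-aryloxy)-2,3,4-trimethoxyphenoxy]-2,6-dimethoxybenzaldehyde
Product: 18 4-[6-(AB-aryloxy)-2,3,4-trimethoxyphenoxy]-2,6-dimethoxyphenol, via aryl formate 17 (not isolated)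
Conditions: mCPBA, CH2Cl2, 0 °C to rt; aq. Na2SO3/NaHCO3 wash; then K2CO3 (cat.), MeOH/THF, rt
Reagents that add atoms: 3-chloroperoxybenzoic acid (mCPBA), O=C(OO)c1cccc(Cl)c1
Why: Dakin-type Baeyer–Villiger oxidation as in step 2; the di-ortho-methoxy aldehyde reacts with the peracid faster than the fully substituted ether rings do.

Step 9
Reactants: 2 4-fluoro-2,6-dimethoxybenzaldehyde
Product: 19 4-fluoro-3-iodo-2,6-dimethoxybenzaldehyde
Conditions: N-iodosuccinimide, TFA (cat.), MeCN, rt
Reagents that add atoms: N-iodosuccinimide, O=C1CCC(=O)N1I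
Why: Electrophilic aromatic iodination; the two equivalent open positions are ortho to one methoxy group, para to the other and meta to the formyl group, so only one product can form.

Step 10
Reactants: 19 4-fluoro-3-iodo-2,6-dimethoxybenzaldehyde
Product: 20 1-(dimethoxymethyl)-4-fluoro-3-iodo-2,6-dimethoxybenzene
Conditions: HC(OMe)3, TsOH·H2O (cat.), MeOH, rt; Et3N quench
Reagents that add atoms: trimethyl orthoformate, COC(OC)OC
Why: Acid-catalysed acetalisation; masking the formyl group removes the para activation of the fluoride, so the phenoxide of the next step cannot attack the C–F carbon.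

Step 11
Reactants: 20 1-(dimethoxymethyl)-4-fluoro-3-iodo-2,6-dimethoxybenzene; 21 3,4,5-trimethoxyphenol
Product: 23 4-fluoro-2,6-dimethoxy-3-(3,4,5-trimethoxyphenoxy)benzaldehyde, via dimethyl acetal 22 (not isolated)
Conditions: CuI (10 mol %), picolinic acid (20 mol %), K3PO4, DMSO, 90 °C, argon; then 1 M HCl, THF, rt
Reagents that add atoms: water, O
Why: Ullmann diaryl ether synthesis at the C–I bond with an unhindered, electron-rich phenol, the unactivated C–F bond staying intact; acidic hydrolysis of the acetal then restores the formyl group as activator.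

Step 12
Reactants: 18 4-[6-(AB-aryloxy)-2,3,4-trimethoxyphenoxy]-2,6-dimethoxyphenol; 23 4-fluoro-2,6-dimethoxy-3-(3,4,5-trimethoxyphenoxy)benzaldehyde
Product: 24 4-{4-[6-(AB-aryloxy)-2,3,4-trimethoxyphenoxy]-2,6-dimethoxyphenoxy}-2,6-dimethoxy-3-(3,4,5-trimethoxyphenoxy)benzaldehyde
Conditions: Cs2CO3, DMSO, 110 °C, argon
Reagents that add atoms: none
Why: Nucleophilic aromatic substitution of the para-formyl-activated fluoride; the neighbouring aryloxy group is meta to the formyl group and is not displaced, so only the fluoride leaves.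

Step 13
Reactants: 24 4-{4-[6-(AB-aryloxy)-2,3,4-trimethoxyphenoxy]-2,6-dimethoxyphenoxy}-2,6-dimethoxy-3-(3,4,5-trimethoxyphenoxy)benzaldehyde
Product: 26 4-{4-[6-(AB-aryloxy)-2,3,4-trimethoxyphenoxy]-2,6-dimethoxyphenoxy}-2,6-dimethoxy-3-(3,4,5-trimethoxyphenoxy)phenol, via aryl formate 25 (not isolated)
Conditions: mCPBA, CH2Cl2, 0 °C to rt; aq. Na2SO3/NaHCO3 wash; then K2CO3 (cat.), MeOH/THF, rt
Reagents that add atoms: 3-chloroperoxybenzoic acid (mCPBA), O=C(OO)c1cccc(Cl)c1
Why: Dakin-type Baeyer–Villiger oxidation; it places the last oxygen on ring E, and the free hydroxyl needs no protection because only the global deprotection follows.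

Step 14
Reactants: 26 4-{4-[6-(AB-aryloxy)-2,3,4-trimethoxyphenoxy]-2,6-dimethoxyphenoxy}-2,6-dimethoxy-3-(3,4,5-trimethoxyphenoxy)phenol
Product: 27 5-(2,6-dihydroxy-4-{2,3,4-trihydroxy-6-[2,6-dihydroxy-4-(2,4,6-trihydroxyphenoxy)phenoxy]phenoxy}phenoxy)-4-(3,4,5-trihydroxyphenoxy)benzene-1,2,3-triol (target)
Conditions: BBr3 (excess), CH2Cl2, −78 °C to rt, argon; then MeOH and degassed water, 0 °C; reversed-phase or size-exclusion purification under argon
Reagents that add atoms: none
Why: Lewis-acid cleavage of aryl methyl ethers (boron coordinates the ether oxygen and bromide attacks the methyl carbon); diaryl ethers have no alkyl carbon to attack and should remain intact.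

## Compound list

1 | 2,4,6-trimethoxyphenol | COc1cc(OC)c(O)c(OC)c1 | starting material
2 | 4-fluoro-2,6-dimethoxybenzaldehyde | COc1cc(F)cc(OC)c1C=O | starting material
3 | 2,6-dimethoxy-4-(2,4,6-trimethoxyphenoxy)benzaldehyde | COc1cc(OC)c(Oc2cc(OC)c(C=O)c(OC)c2)c(OC)c1 | intermediate
4 | 2,6-dimethoxy-4-(2,4,6-trimethoxyphenoxy)phenyl formate | COc1cc(OC)c(Oc2cc(OC)c(OC=O)c(OC)c2)c(OC)c1 | intermediate
5 | 2,6-dimethoxy-4-(2,4,6-trimethoxyphenoxy)phenol | COc1cc(OC)c(Oc2cc(OC)c(O)c(OC)c2)c(OC)c1 | intermediate
6 | 1,1-dibromoethene | C=C(Br)Br | starting material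
7 | 2-[(1-bromoethenyl)oxy]-1,3-dimethoxy-5-(2,4,6-trimethoxyphenoxy)benzene | COc1cc(OC)c(Oc2cc(OC)c(OC(Br)=C)c(OC)c2)c(OC)c1 | intermediate
8 | dimethyl squarate (3,4-dimethoxycyclobut-3-ene-1,2-dione) | COC1=C(OC)C(=O)C1=O | starting material
9 | {1-[2,6-dimethoxy-4-(2,4,6-trimethoxyphenoxy)phenoxy]ethenyl}lithium | [Li]C(=C)Oc1c(OC)cc(Oc2c(OC)cc(OC)cc2OC)cc1OC | intermediate
10 | lithium 1-{1-[2,6-dimethoxy-4-(2,4,6-trimethoxyphenoxy)phenoxy]ethenyl}-2,3-dimethoxy-4-oxocyclobut-2-en-1-olate (racemic) | [Li+].[O-]C1(C(=C)Oc2c(OC)cc(Oc3c(OC)cc(OC)cc3OC)cc2OC)C(OC)=C(OC)C1=O | intermediate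
11 | 4-{[tert-butyl(dimethyl)silyl]oxy}-4-{1-[2,6-dimethoxy-4-(2,4,6-trimethoxyphenoxy)phenoxy]ethenyl}-2,3-dimethoxycyclobut-2-en-1-one (racemic) | COC1=C(OC)C(O[Si](C)(C)C(C)(C)C)(C(=C)Oc2c(OC)cc(Oc3c(OC)cc(OC)cc3OC)cc2OC)C1=O | intermediate
12 | (3Z)-4-{[tert-butyl(dimethyl)silyl]oxy}-5-[2,6-dimethoxy-4-(2,4,6-trimethoxyphenoxy)phenoxy]-2,3-dimethoxyhexa-1,3,5-trien-1-one | COC(=C=O)/C(OC)=C(\C(=C)Oc1c(OC)cc(Oc2c(OC)cc(OC)cc2OC)cc1OC)O[Si](C)(C)C(C)(C)C | intermediate
13 | 4-{[tert-butyl(dimethyl)silyl]oxy}-5-[2,6-dimethoxy-4-(2,4,6-trimethoxyphenoxy)phenoxy]-2,3-dimethoxycyclohexa-2,4-dien-1-one | COC1=C(OC)C(O[Si](C)(C)C(C)(C)C)=C(Oc2c(OC)cc(Oc3c(OC)cc(OC)cc3OC)cc2OC)CC1=O | intermediate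
14 | 4-{[tert-butyl(dimethyl)silyl]oxy}-5-[2,6-dimethoxy-4-(2,4,6-trimethoxyphenoxy)phenoxy]-2,3-dimethoxyphenol | COc1c(OC)c(O[Si](C)(C)C(C)(C)C)c(Oc2c(OC)cc(Oc3c(OC)cc(OC)cc3OC)cc2OC)cc1O | intermediate
15 | tert-butyl{6-[2,6-dimethoxy-4-(2,4,6-trimethoxyphenoxy)phenoxy]-2,3,4-trimethoxyphenoxy}dimethylsilane | COc1c(OC)c(O[Si](C)(C)C(C)(C)C)c(Oc2c(OC)cc(Oc3c(OC)cc(OC)cc3OC)cc2OC)cc1OC | intermediate
16 | 4-{6-[2,6-dimethoxy-4-(2,4,6-trimethoxyphenoxy)phenoxy]-2,3,4-trimethoxyphenoxy}-2,6-dimethoxybenzaldehyde | COc1c(OC)c(Oc2cc(OC)c(C=O)c(OC)c2)c(Oc2c(OC)cc(Oc3c(OC)cc(OC)cc3OC)cc2OC)cc1OC | intermediate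
17 | 4-{6-[2,6-dimethoxy-4-(2,4,6-trimethoxyphenoxy)phenoxy]-2,3,4-trimethoxyphenoxy}-2,6-dimethoxyphenyl formate | COc1c(OC)c(Oc2cc(OC)c(OC=O)c(OC)c2)c(Oc2c(OC)cc(Oc3c(OC)cc(OC)cc3OC)cc2OC)cc1OC | intermediate
18 | 4-{6-[2,6-dimethoxy-4-(2,4,6-trimethoxyphenoxy)phenoxy]-2,3,4-trimethoxyphenoxy}-2,6-dimethoxyphenol | COc1c(OC)c(Oc2cc(OC)c(O)c(OC)c2)c(Oc2c(OC)cc(Oc3c(OC)cc(OC)cc3OC)cc2OC)cc1OC | intermediate
19 | 4-fluoro-3-iodo-2,6-dimethoxybenzaldehyde | COc1cc(F)c(I)c(OC)c1C=O | intermediate
20 | 1-(dimethoxymethyl)-4-fluoro-3-iodo-2,6-dimethoxybenzene | COc1cc(F)c(I)c(OC)c1C(OC)OC | intermediate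
21 | 3,4,5-trimethoxyphenol | COc1cc(O)cc(OC)c1OC | starting material
22 | 1-(dimethoxymethyl)-4-fluoro-2,6-dimethoxy-3-(3,4,5-trimethoxyphenoxy)benzene | COc1cc(F)c(Oc2cc(OC)c(OC)c(OC)c2)c(OC)c1C(OC)OC | intermediate
23 | 4-fluoro-2,6-dimethoxy-3-(3,4,5-trimethoxyphenoxy)benzaldehyde | COc1cc(F)c(Oc2cc(OC)c(OC)c(OC)c2)c(OC)c1C=O | intermediate
24 | 4-(4-{6-[2,6-dimethoxy-4-(2,4,6-trimethoxyphenoxy)phenoxy]-2,3,4-trimethoxyphenoxy}-2,6-dimethoxyphenoxy)-2,6-dimethoxy-3-(3,4,5-trimethoxyphenoxy)benzaldehyde | COc1c(OC)c(Oc2cc(OC)c(Oc3cc(OC)c(C=O)c(OC)c3Oc3cc(OC)c(OC)c(OC)c3)c(OC)c2)c(Oc2c(OC)cc(Oc3c(OC)cc(OC)cc3OC)cc2OC)cc1OC | intermediate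
25 | 4-(4-{6-[2,6-dimethoxy-4-(2,4,6-trimethoxyphenoxy)phenoxy]-2,3,4-trimethoxyphenoxy}-2,6-dimethoxyphenoxy)-2,6-dimethoxy-3-(3,4,5-trimethoxyphenoxy)phenyl formate | COc1c(OC)c(Oc2cc(OC)c(Oc3cc(OC)c(OC=O)c(OC)c3Oc3cc(OC)c(OC)c(OC)c3)c(OC)c2)c(Oc2c(OC)cc(Oc3c(OC)cc(OC)cc3OC)cc2OC)cc1OC | intermediate
26 | 4-(4-{6-[2,6-dimethoxy-4-(2,4,6-trimethoxyphenoxy)phenoxy]-2,3,4-trimethoxyphenoxy}-2,6-dimethoxyphenoxy)-2,6-dimethoxy-3-(3,4,5-trimethoxyphenoxy)phenol | COc1c(OC)c(Oc2cc(OC)c(Oc3cc(OC)c(O)c(OC)c3Oc3cc(OC)c(OC)c(OC)c3)c(OC)c2)c(Oc2c(OC)cc(Oc3c(OC)cc(OC)cc3OC)cc2OC)cc1OC | intermediate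
27 | 5-(2,6-dihydroxy-4-{2,3,4-trihydroxy-6-[2,6-dihydroxy-4-(2,4,6-trihydroxyphenoxy)phenoxy]phenoxy}phenoxy)-4-(3,4,5-trihydroxyphenoxy)benzene-1,2,3-triol (CNP0114537.0) | Oc1cc(O)c(Oc2cc(O)c(Oc3cc(O)c(O)c(O)c3Oc3cc(O)c(Oc4cc(O)c(O)c(O)c4Oc4cc(O)c(O)c(O)c4)c(O)c3)c(O)c2)c(O)c1 | target

## Step count and least certain steps

Total: 14 steps. Longest linear sequence: 11 steps (steps 1 to 8 and 12 to 14). Steps 9 to 11 are the three-step branch to 23.

**Step 5 (key step).** The most likely failure is diversion of the dienylketene before the 6π closure. It could be trapped by adventitious nucleophiles, or the electron-rich enol ether could react bimolecularly, because the silyloxy and the bulky aryloxy group on neighbouring carbons crowd the closing termini. Loss of the silyl group followed by air oxidation to the quinone is the second concern. The fallback builds ring C without any rearrangement, by the substitution/oxidation logic used for ring E.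
- It sets out from 20 and 5. Copper-catalysed coupling of 20 with benzyl alcohol (CuI, 1,10-phenanthroline, Cs2CO3, toluene, 110 °C) would give 3-(benzyloxy)-1-(dimethoxymethyl)-4-fluoro-2,6-dimethoxybenzene F1, and dilute acid would give 3-(benzyloxy)-4-fluoro-2,6-dimethoxybenzaldehyde F2.
- Substitution of the fluoride by the phenoxide of 5 (Cs2CO3, DMSO) would give 3-(benzyloxy)-2,6-dimethoxy-4-(AB-aryloxy)benzaldehyde F3.
- Peracid oxidation would pass through 3-(benzyloxy)-2,6-dimethoxy-4-(AB-aryloxy)phenyl formate F4 to 3-(benzyloxy)-2,6-dimethoxy-4-(AB-aryloxy)phenol F5.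
- Methylation would give 1-(benzyloxy)-2,3,4-trimethoxy-6-(AB-aryloxy)benzene F6, and hydrogenolysis (H2, Pd/C) would give 2,3,4-trimethoxy-6-(AB-aryloxy)phenol F7.
- Substitution of 2 by the phenoxide of F7 (Cs2CO3, DMSO) rejoins the route at 16.

**Step 3.** The hindered 2,6-dimethoxyphenoxide may couple slowly. Base could meanwhile strip HBr from 6 or from 7 to give alkynes, a second substitution could give the ketene acetal, and 7 could hydrolyse to the aryl acetate on work-up. The fallback makes the same bromide by addition instead of coupling.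
- It sets out from 5. K2CO3 and trichloroethene in DMF would give 2-{[(E)-1,2-dichloroethenyl]oxy}-1,3-dimethoxy-5-(2,4,6-trimethoxyphenoxy)benzene F8.
- Two equivalents of n-BuLi at −78 °C followed by methanol would give 2-(ethynyloxy)-1,3-dimethoxy-5-(2,4,6-trimethoxyphenoxy)benzene F9.
- One equivalent of HBr (from Me3SiBr and methanol at −78 °C) should add in the Markovnikov sense through the ketenium ion and rejoin the route at 7.

**Step 4.** The lithium carbenoid 9 may decompose by loss of lithium aryloxide, or be protonated, before it reaches 8. Elimination of HBr from 7 by n-BuLi may compete with exchange, and silylation of the crowded alkoxide may be incomplete. The fallback avoids the vinyl anion altogether and uses the alkynyl counterpart of the same squarate chemistry; it therefore also replaces steps 5 to 7.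
- It sets out from 5 through the dichlorovinyl ether F8. Two equivalents of n-BuLi would give {[2,6-dimethoxy-4-(2,4,6-trimethoxyphenoxy)phenoxy]ethynyl}lithium F10.
- Addition to 8 would give 4-hydroxy-2,3-dimethoxy-4-[(AB-aryloxy)ethynyl]cyclobut-2-en-1-one F11.
- Heating in toluene should rearrange F11 to 2,3-dimethoxy-5-(AB-aryloxy)cyclohexa-2,5-diene-1,4-dione F12, and Na2S2O4 would reduce it to 2,3-dimethoxy-5-(AB-aryloxy)benzene-1,4-diol F13.
- Mono-methylation at the less hindered hydroxyl (one equivalent of K2CO3 and MeI) would give the phenol F7, and substitution of 2 rejoins the route at 16. The cost is that the mono-methylation must be selective.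

**Step 12.** The substitution joins a di-ortho-methoxy phenoxide to a fluoride with an ortho aryloxy group. Slow addition caused by this compression may let the aldehyde or the phenoxide degrade at the temperature needed. The fallback forms the two ethers of ring E in the opposite order.
- It sets out from 18 and 19. The fluoride of 19 has a smaller neighbour and is additionally activated by it, so substitution (Cs2CO3, DMSO) would give 4-{4-[6-(AB-aryloxy)-2,3,4-trimethoxyphenoxy]-2,6-dimethoxyphenoxy}-3-iodo-2,6-dimethoxybenzaldehyde F14.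
- Copper-catalysed coupling of F14 with 21 (CuI, picolinic acid, K3PO4) rejoins the route at 24.

**Step 14.** Fifteen ether cleavages must all go to completion. Partially demethylated borate complexes may precipitate and stall, and the free polyphenol may oxidise or be lost during isolation. The fallback changes the isolation strategy.
- It sets out from 26. The crude product of the BBr3 treatment would be acetylated (Ac2O, pyridine) to the hexadecaacetate of the target F15.
- F15 can be purified on silica and checked for residual methyl groups. Deacetylation with catalytic NaOMe in degassed methanol, then acidic resin, comes back at 27.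

## Further compounds

F1 | step 5 | 3-(benzyloxy)-1-(dimethoxymethyl)-4-fluoro-2,6-dimethoxybenzene | COc1cc(F)c(OCc2ccccc2)c(OC)c1C(OC)OC
F2 | step 5 | 3-(benzyloxy)-4-fluoro-2,6-dimethoxybenzaldehyde | COc1cc(F)c(OCc2ccccc2)c(OC)c1C=O
F3 | step 5 | 3-(benzyloxy)-4-[2,6-dimethoxy-4-(2,4,6-trimethoxyphenoxy)phenoxy]-2,6-dimethoxybenzaldehyde | COc1cc(Oc2c(OC)cc(Oc3c(OC)cc(OC)cc3OC)cc2OC)c(OCc2ccccc2)c(OC)c1C=O
F4 | step 5 | 3-(benzyloxy)-4-[2,6-dimethoxy-4-(2,4,6-trimethoxyphenoxy)phenoxy]-2,6-dimethoxyphenyl formate | COc1cc(Oc2c(OC)cc(Oc3c(OC)cc(OC)cc3OC)cc2OC)c(OCc2ccccc2)c(OC)c1OC=O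
F5 | step 5 | 3-(benzyloxy)-4-[2,6-dimethoxy-4-(2,4,6-trimethoxyphenoxy)phenoxy]-2,6-dimethoxyphenol | COc1cc(Oc2c(OC)cc(Oc3c(OC)cc(OC)cc3OC)cc2OC)c(OCc2ccccc2)c(OC)c1O
F6 | step 5 | 1-(benzyloxy)-6-[2,6-dimethoxy-4-(2,4,6-trimethoxyphenoxy)phenoxy]-2,3,4-trimethoxybenzene | COc1cc(Oc2c(OC)cc(Oc3c(OC)cc(OC)cc3OC)cc2OC)c(OCc2ccccc2)c(OC)c1OC
F7 | step 5 | 6-[2,6-dimethoxy-4-(2,4,6-trimethoxyphenoxy)phenoxy]-2,3,4-trimethoxyphenol | COc1cc(Oc2c(OC)cc(Oc3c(OC)cc(OC)cc3OC)cc2OC)c(O)c(OC)c1OC
F8 | step 3 | 2-{[(E)-1,2-dichloroethenyl]oxy}-1,3-dimethoxy-5-(2,4,6-trimethoxyphenoxy)benzene | COc1cc(OC)c(Oc2cc(OC)c(O/C(Cl)=C\Cl)c(OC)c2)c(OC)c1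
F9 | step 3 | 2-(ethynyloxy)-1,3-dimethoxy-5-(2,4,6-trimethoxyphenoxy)benzene | COc1cc(OC)c(Oc2cc(OC)c(OC#C)c(OC)c2)c(OC)c1
F10 | step 4 | {[2,6-dimethoxy-4-(2,4,6-trimethoxyphenoxy)phenoxy]ethynyl}lithium | [Li]C#COc1c(OC)cc(Oc2c(OC)cc(OC)cc2OC)cc1OC
F11 | step 4 | 4-{[2,6-dimethoxy-4-(2,4,6-trimethoxyphenoxy)phenoxy]ethynyl}-4-hydroxy-2,3-dimethoxycyclobut-2-en-1-one (racemic) | COC1=C(OC)C(O)(C#COc2c(OC)cc(Oc3c(OC)cc(OC)cc3OC)cc2OC)C1=O
F12 | step 4 | 5-[2,6-dimethoxy-4-(2,4,6-trimethoxyphenoxy)phenoxy]-2,3-dimethoxycyclohexa-2,5-diene-1,4-dione | COC1=C(OC)C(=O)C(Oc2c(OC)cc(Oc3c(OC)cc(OC)cc3OC)cc2OC)=CC1=O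
F13 | step 4 | 5-[2,6-dimethoxy-4-(2,4,6-trimethoxyphenoxy)phenoxy]-2,3-dimethoxybenzene-1,4-diol | COc1c(OC)c(O)c(Oc2c(OC)cc(Oc3c(OC)cc(OC)cc3OC)cc2OC)cc1O
F14 | step 12 | 4-(4-{6-[2,6-dimethoxy-4-(2,4,6-trimethoxyphenoxy)phenoxy]-2,3,4-trimethoxyphenoxy}-2,6-dimethoxyphenoxy)-3-iodo-2,6-dimethoxybenzaldehyde | COc1c(OC)c(Oc2cc(OC)c(Oc3cc(OC)c(C=O)c(OC)c3I)c(OC)c2)c(Oc2c(OC)cc(Oc3c(OC)cc(OC)cc3OC)cc2OC)cc1OC
F15 | step 14 | hexadecaacetate of the target | CC(=O)Oc1cc(OC(C)=O)c(Oc2cc(OC(C)=O)c(Oc3cc(OC(C)=O)c(OC(C)=O)c(OC(C)=O)c3Oc3cc(OC(C)=O)c(Oc4cc(OC(C)=O)c(OC(C)=O)c(OC(C)=O)c4Oc4cc(OC(C)=O)c(OC(C)=O)c(OC(C)=O)c4)c(OC(C)=O)c3)c(OC(C)=O)c2)c(OC(C)=O)c1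
A1 | alternative 1 | hexadecamethyl ether of the target | COc1cc(OC)c(Oc2cc(OC)c(Oc3cc(OC)c(OC)c(OC)c3Oc3cc(OC)c(Oc4cc(OC)c(OC)c(OC)c4Oc4cc(OC)c(OC)c(OC)c4)c(OC)c3)c(OC)c2)c(OC)c1
A2 | alternative 1 | tris-depside (aryl esters at the A/B, C/D and E/F junctions, all hydroxyls methylated) | COc1cc(OC)c(OC(=O)c2cc(OC)c(Oc3cc(OC)c(OC)c(OC)c3OC(=O)c3cc(OC)c(Oc4cc(OC)c(OC)c(OC)c4OC(=O)c4cc(OC)c(OC)c(OC)c4)c(OC)c3)c(OC)c2)c(OC)c1
A3 | alternative 2 | hexamer with ring D as free phenol and ethyl ether, all other hydroxyls methylated | COc1cc(OC)c(Oc2cc(OC)c(Oc3cc(OC)c(OC)c(OC)c3Oc3cc(O)c(Oc4cc(OC)c(OC)c(OC)c4Oc4cc(OC)c(OC)c(OC)c4)c(OCC)c3)c(OC)c2)c(OC)c1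
A4 | alternative 2 | 3-ethoxy-4-[3,4,5-trimethoxy-2-(3,4,5-trimethoxyphenoxy)phenoxy]cyclobut-2-en-1-one (racemic) | CCOC1=CC(=O)C1Oc1cc(OC)c(OC)c(OC)c1Oc1cc(OC)c(OC)c(OC)c1
A5 | alternative 2 | 1-(ethynyloxy)-6-[2,6-dimethoxy-4-(2,4,6-trimethoxyphenoxy)phenoxy]-2,3,4-trimethoxybenzene | C#COc1c(OC)c(OC)c(OC)cc1Oc1c(OC)cc(Oc2c(OC)cc(OC)cc2OC)cc1OC
A6 | alternative 3 | hexamer with ring A as free triol and rings B to F methylated | Oc1cc(O)c(Oc2cc(OC)c(Oc3cc(OC)c(OC)c(OC)c3Oc3cc(OC)c(Oc4cc(OC)c(OC)c(OC)c4Oc4cc(OC)c(OC)c(OC)c4)c(OC)c3)c(OC)c2)c(O)c1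
A7 | alternative 3 | methyl 6-aryloxy-3,5-dioxohexanoate carrying the methylated rings B to F | COC(=O)CC(=O)CC(=O)COc1c(OC)cc(Oc2cc(OC)c(OC)c(OC)c2Oc2cc(OC)c(Oc3cc(OC)c(OC)c(OC)c3Oc3cc(OC)c(OC)c(OC)c3)c(OC)c2)cc1OC
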